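Abbreviations: SEM = CH2OCH2CH2SiMe3 (2-(trimethylsilyl)ethoxymethyl), prenyl = 3-methylbut-2-en-1-yl, Bpin = 4,4,5,5-tetramethyl-1,3,2-dioxaborolan-2-yl. Compound numbers are those of the steps and the compound list below.

## Analysis of the target

Target 19 is a 3-hydroxyisoflavanone: ring A is fused to a dihydropyranone ring C (O1, C2H2, C3, C4=O), and C3 carries both a hydroxyl group and ring B. Ring A bears the C5 hydroxyl, hydrogen-bonded to the C4 carbonyl, and the C7 methoxy group; ring B is contiguously substituted with a 2′-methoxy, a 3′-prenyl and a 4′-hydroxy group. C3 is the only stereocentre and is (S) (priorities OH > C4 > C2 > aryl). It is a fully substituted tertiary benzylic α-ketol, so there is no second centre to relate it to, it cannot be epimerised, and it cannot be corrected once made. Acid is the main threat: it can ionise the tertiary benzylic C3–O bond (loss of water across C2–C3 leads to the isoflavone) and it cyclises the 3′-prenyl group onto the 4′-phenol. The prenyl alkene also rules out hydrogenolysis, peracids and electrophilic halogen, and the electron-rich phenols are easily oxidised. The difficulty is therefore to set, in absolute terms, an oxygenated quaternary centre lying between a carbonyl group and an electron-rich arene, and to free three phenols at the end without acid or hydrogen. The strategy rests on the O1–C2–C3(OH) array: two oxygens on adjacent carbons, one of them the ring oxygen on a CH2 group, are what an oxirane across C2–C3 leaves behind when a ring A oxygen opens it at C2. Before ring C exists, the acyl-bearing carbon of ring A is flanked by two equivalent oxygens (the future O1 and C5–OH), so they need not be told apart.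

## Retrosynthetic reasoning

**O1–C2.** In 19 the ether bond O1–C2 is cut and the C3 hydroxyl is read as a former oxirane oxygen. This leads back, through the ring B ether 18 and the ring A phenoxide 17, to epoxy ketone 16, in which all three phenols are masked as fluoride-labile SEM acetals. The cut is made here and not at C3–O, C3–C4 or C4–C4a because it is the one ring C bond whose formation leaves the stereocentre untouched. Ring closure and stereocontrol are thereby separated, and the tertiary alcohol appears only in the last step and never needs protection. The forward reaction has to free the ring A oxygens under basic, non-ionising conditions, open the oxirane at its CH2 carbon and not at the quaternary carbon, and then remove the ring B acetal.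

**C4–C4a.** Ketone 16 is cut between the carbonyl carbon and ring A, by way of carbinol 15, into aldehyde 11 and aryllithium 14. 14 is the metalation product of the symmetric bis(acetal) 13, which comes from diphenol 12. This cut is preferred to one at C3–C4 because 11 holds the complete stereocentre on a carbon without hydrogen, so nothing can epimerise during the addition. Ring A enters as a nucleophile metalated where both acetal oxygens direct. The price is one oxidation after the coupling, which also erases the uncontrolled carbinol centre of 15.

**Oxirane oxygen.** Aldehyde 11 is traced to epoxy alcohol 10 and this to the 2-arylallyl alcohol 9. The primary allylic hydroxyl of 9 lets a titanium tartrate catalyst deliver oxygen to one face of the 1,1-disubstituted alkene. The trisubstituted prenyl alkene has no such handle and stays out; a peracid or a dihydroxylation would attack it first. The tartrate of the D series is required: it gives (R)-10. The same carbon is called (S) in 11, 15 and 16 only because the oxidised carbon then outranks the ring CH2.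

**C1′–C3.** Allylic alcohol 9 is cut at the aryl–alkenyl bond into boronate 7 and alkenyl bromide 8, to be joined by palladium-catalysed coupling; 7 derives from aryl chloride 6. This brings in the three carbons of the future C2–C3–C4 unit in one piece with the hydroxyl in place.

**C3′–CH2 of the prenyl group.** 6 is cut between ring B and the prenyl CH2 into 3 and aryl chloride 2, through aryllithium 4 and arylcopper 5; 2 is the acetal of phenol 1. The carbon between the methoxy and the acetal oxygen is where both direct the metalation, so the contiguous 1′,2′,3′,4′ pattern follows from the substitution of 1 without isomer separation. Chlorine, not a heavier halogen, sits at C1′ because it must survive an alkyllithium in this step and still be activated by palladium in the next.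

## Alternatives that were turned down

**Alternative 1:** Here C3–O and C2–C3 are cut together. A rhodium carbenoid, formed by Rh2(OAc)4 from the diaryl α-diazo ketone A1, would take up water to give a protic oxonium ylide, and this would add to formaldehyde to give the dihydroxy ketone A2.
- For it: A1 comes from a deoxybenzoin, the shortest assembly of the isoflavonoid skeleton. The quaternary centre and both C3 substituents arise in one catalytic step, and no chiral intermediate is carried. In convergence and bond economy of the key step it is stronger than the chosen route.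
- Against it: the absolute configuration would depend on a chiral co-catalyst discriminating the faces of an enol-type intermediate towards the smallest possible aldehyde, for which there is no predictive model. The carbenoid is flanked by the 2′-methoxy group and two acetal oxygens, which invite C–H insertion and ether ylide formation; the prenyl alkene can be cyclopropanated; a simple 1,2-proton shift gives the benzoin instead. A2 is a β-hydroxy ketone and can lose formaldehyde by retro-aldol cleavage. Ring C is still open after the key step: a ring A phenol must be freed and the primary alcohol activated selectively, and the methoxymethyl ethers then need acid, which endangers the tertiary carbinol and the prenyl/phenol pair.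
- Comparison: the chosen strategy offers a stereocentre fixed by a reagent with a known face rule, and ring closure and deprotection in one basic final step.

**Alternative 2:** Here O1–C8a and C4–C4a are cut together. The primary alkoxide of hydroxy ester A3 would add to the aryne released by CsF from silylaryl triflate A4, and the aryl anion so formed would acylate on the ester to give the tris(methoxymethyl) ether A5.
- For it: two bonds to ring A and ring C form in one step. The alkoxy group next to the aryne bond steers the alkoxide to the distal carbon, so the regiochemistry is built in. No aryllithium and no oxidation-level changes are needed at the coupling stage; on these points it is as strong as or stronger than the chosen route.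
- Against it: the stereochemical problem is only moved. A3 already contains the quaternary carbinol and would have to be made by the same kind of epoxidation or by a dihydroxylation that the prenyl alkene does not tolerate. Its tertiary benzylic hydroxyl must be protected, and later deprotected with acid at the most ionisable position of the molecule. The aryl anion must attack an ester next to a quaternary carbon and may instead be protonated by the hydroxyl of a second molecule, which stops at the aryl ether. A4, with three oxygen substituents and an ortho silyl triflate pair, needs several steps of its own.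
- Comparison: the overall step count would exceed that of the chosen route, which forms the tertiary alcohol last and so never has to protect or unmask it.

**Alternative 3:** Here C3–C4 is cut. A chiral triazolium-derived carbene would convert the ring A aldehyde of keto aldehyde A6 into an acyl anion equivalent that adds to the tethered ring B aryl ketone, giving the bis(methoxymethyl) ether A7.
- For it: this is the shortest plan. A6 is one O-alkylation away from a salicylaldehyde and an α-halo ketone. The stereocentre is created catalytically in the ring-closing step, and intramolecular aldehyde–ketone benzoin closure to 3-hydroxychromanones is an established carbene-catalysed reaction type. In step and atom economy it is clearly stronger than the chosen route.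
- Against it: the aldehyde of A6 has oxygen substituents at both ortho positions, which slows formation of the acyl anion equivalent. The acceptor ketone is electron-rich and ortho-substituted, so it is a poor electrophile. The acidic O–CH2–C=O group can close onto the aldehyde by aldol condensation to an aroylbenzofuran under the base needed for the carbene. The benzoin step is reversible, so enantiomeric purity is not secured by a fixed rule and may erode. The α-halo ketone must be made in the presence of the prenyl alkene, and the end game again needs acid for the acetals.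
- Comparison: the chosen strategy is longer, but its configuration comes from a reagent-controlled epoxidation of predictable sense and its last step is basic.

Key step: step 10

Assumption: the face rule of the titanium tartrate epoxidation for 2-substituted primary allylic alcohols is taken to hold for 9, and the two acetals ortho to the ketone in 16 are taken to be lost before the one on ring B; the outcome does not depend on the second point.

## Route

Step 1
Reactants: 1 4-chloro-3-methoxyphenol
Product: 2 1-chloro-2-methoxy-4-(SEM-oxy)benzene
Conditions: SEMCl, iPr2NEt, CH2Cl2, 0 °C to rt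
Reagents that add atoms: 2-(trimethylsilyl)ethoxymethyl chloride (SEMCl), C[Si](C)(C)CCOCCl
Why: O-alkylation of the phenol by the chloromethyl ether (acetal formation); the acetal oxygen is the metalation director of step 2 and the group is cleaved by fluoride, not acid.

Step 2
Reactants: 2 1-chloro-2-methoxy-4-(SEM-oxy)benzene; 3 prenyl bromide
Product: 6 1-chloro-2-methoxy-3-prenyl-4-(SEM-oxy)benzene, via aryllithium 4 (not isolated), via arylcopper 5 (not isolated)
Conditions: n-BuLi, THF, 0 °C; CuBr·SMe2, −78 °C; then 3, −78 °C to rt
Reagents that add atoms: none
Why: Directed ortho-metalation at the carbon flanked by the methoxy and acetal oxygens, then copper-mediated allylic substitution at the primary carbon of 3 without allylic transposition; n-BuLi does not exchange chlorine and the lithiated carbon is not next to it, so no aryne pathway opens.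

Step 3
Reactants: 6 1-chloro-2-methoxy-3-prenyl-4-(SEM-oxy)benzene
Product: 7 2-[2-methoxy-3-prenyl-4-(SEM-oxy)phenyl]-4,4,5,5-tetramethyl-1,3,2-dioxaborolane
Conditions: B2pin2, Pd2(dba)3 (cat.), XPhos, KOAc, 1,4-dioxane, 100 °C
Reagents that add atoms: bis(pinacolato)diboron, CC1(C)OB(OC1(C)C)B1OC(C)(C)C(C)(C)O1
Why: Miyaura borylation of an aryl chloride; the bulky electron-rich biarylphosphine allows oxidative addition into the electron-rich C–Cl bond, and the weak acetate base keeps the boronate from coupling with remaining chloride.

Step 4
Reactants: 7 aryl pinacol boronate; 8 2-bromoprop-2-en-1-ol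
Product: 9 2-[2-methoxy-3-prenyl-4-(SEM-oxy)phenyl]prop-2-en-1-ol
Conditions: Pd(dppf)Cl2 (cat.), K2CO3, 1,4-dioxane/H2O, 80 °C
Reagents that add atoms: none
Why: Suzuki–Miyaura coupling of the aryl boronate with the alkenyl bromide joins C1′ to the future C3 and gives the 2-arylallyl alcohol directly; the free hydroxyl and the prenyl alkene are spectators.

Step 5
Reactants: 9 2-[2-methoxy-3-prenyl-4-(SEM-oxy)phenyl]prop-2-en-1-ol
Product: 10 {(2R)-2-[2-methoxy-3-prenyl-4-(SEM-oxy)phenyl]oxiran-2-yl}methanol
Conditions: Ti(OiPr)4 (cat.), D-(−)-diethyl tartrate, t-BuOOH, 4 Å MS, CH2Cl2, −20 °C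
Reagents that add atoms: tert-butyl hydroperoxide, CC(C)(C)OO
Why: Sharpless asymmetric epoxidation: the titanium tartrate complex binds the allylic alkoxide and the hydroperoxide and delivers oxygen to one alkene face, and the D-(−)-tartrate (the one that converts allyl alcohol into (R)-glycidol) should set the quaternary centre as (2R); the prenyl alkene has no directing hydroxyl and is left alone.

Step 6
Reactants: 10 {(2R)-2-[2-methoxy-3-prenyl-4-(SEM-oxy)phenyl]oxiran-2-yl}methanol
Product: 11 (2S)-2-[2-methoxy-3-prenyl-4-(SEM-oxy)phenyl]oxirane-2-carbaldehyde
Conditions: Dess–Martin periodinane, NaHCO3, CH2Cl2, 0 °C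
Reagents that add atoms: none
Why: Buffered Dess–Martin oxidation of the primary alcohol; the α-carbon is quaternary, so the aldehyde cannot epimerise, and the descriptor changes from R to S only because the formyl group now outranks the ring CH2.

Step 7
Reactants: 12 5-methoxyresorcinol
Product: 13 1-methoxy-3,5-bis(SEM-oxy)benzene
Conditions: SEMCl, iPr2NEt, CH2Cl2, 0 °C to rt
Reagents that add atoms: 2-(trimethylsilyl)ethoxymethyl chloride (SEMCl), C[Si](C)(C)CCOCCl
Why: Double O-alkylation of the diphenol to the bis(acetal), which keeps the ring symmetric and provides two cooperating metalation directors.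

Step 8
Reactants: 13 1-methoxy-3,5-bis(SEM-oxy)benzene; 11 (2S)-2-[2-methoxy-3-prenyl-4-(SEM-oxy)phenyl]oxirane-2-carbaldehyde
Product: 15 [4-methoxy-2,6-bis(SEM-oxy)phenyl]{(2S)-2-[2-methoxy-3-prenyl-4-(SEM-oxy)phenyl]oxiran-2-yl}methanol (both carbinol epimers), via aryllithium 14 (not isolated)
Conditions: n-BuLi, THF, 0 °C; then 11, −78 °C; H2O
Reagents that add atoms: none
Why: Directed ortho-metalation at the carbon between the two acetal oxygens (stronger, doubly chelating directors than methoxy), then 1,2-addition of the aryllithium to the non-enolisable aldehyde at low temperature; the new carbinol centre is uncontrolled and is removed by the next oxidation.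

Step 9
Reactants: 15 epoxy carbinol (both epimers)
Product: 16 [4-methoxy-2,6-bis(SEM-oxy)phenyl]{(2S)-2-[2-methoxy-3-prenyl-4-(SEM-oxy)phenyl]oxiran-2-yl}methanone
Conditions: Dess–Martin periodinane, NaHCO3, CH2Cl2, 0 °C to rt
Reagents that add atoms: none
Why: Dess–Martin oxidation of the secondary benzylic carbinol to the aryl ketone under buffered conditions that spare the oxirane, the acetals and the prenyl alkene; both epimers of 15 converge on one ketone.

Step 10
Reactants: 16 epoxy ketone tris(SEM) ether
Product: 19 (3S)-3,5-dihydroxy-3-(4-hydroxy-2-methoxy-3-prenylphenyl)-7-methoxy-2,3-dihydro-4H-chromen-4-one (the target), via ring A diphenoxide 17 (not isolated), via chromanone SEM ether 18 (not isolated)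
Conditions: TBAF, THF/DMPU, 4 Å MS, rt then 50 °C; H2O
Reagents that add atoms: none
Why: Fluoride attacks silicon of each acetal, which fragments to fluorotrimethylsilane, ethylene, formaldehyde and the phenoxide; the two ethers ortho to the ketone should go first because the acyl-stabilised phenoxide is the better leaving group. One ring A phenoxide of 17 then attacks the oxirane CH2 (C2) in an intramolecular SN2 opening that forms O1–C2 and ring C (18), and further heating removes the ring B acetal to give 19. The closest known reaction type is the base-mediated cyclisation of 2′-hydroxyaryl α,β-epoxy ketones to 3-hydroxychromanones (Algar–Flynn–Oyamada manifold), here triggered by fluoride cleavage of aryl SEM ethers. Ring C closes in the 6-endo mode with respect to the oxirane, since both oxirane carbons end up in the new ring. No stereocentre is formed: the C3–O bond is never broken, so the configuration set in step 5 is carried into the carbinol as (S). The selectivity needed is attack at CH2 over 5-exo attack at C3; the carbonyl group activates C3 electronically, but C3 is fully substituted and closed to backside attack, whereas C2 is an unhindered primary carbon, and the basic, non-ionising medium keeps the benzylic C3–O bond from ionising. The two ortho oxygens of ring A are interchanged by rotation about the aryl–carbonyl bond, so either one closes to the same product and the other becomes the C5 hydroxyl.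

## Compound list

1 | 4-chloro-3-methoxyphenol | COc1cc(O)ccc1Cl | starting material
2 | 1-chloro-2-methoxy-4-{[2-(trimethylsilyl)ethoxy]methoxy}benzene | COc1cc(OCOCC[Si](C)(C)C)ccc1Cl | intermediate
3 | prenyl bromide (1-bromo-3-methylbut-2-ene) | CC(C)=CCBr | starting material
4 | (3-chloro-2-methoxy-6-{[2-(trimethylsilyl)ethoxy]methoxy}phenyl)lithium (not isolated; drawn as monomer) | COc1c([Li])c(OCOCC[Si](C)(C)C)ccc1Cl | intermediate
5 | (3-chloro-2-methoxy-6-{[2-(trimethylsilyl)ethoxy]methoxy}phenyl)copper (not isolated; drawn as monomer) | COc1c([Cu])c(OCOCC[Si](C)(C)C)ccc1Cl | intermediate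
6 | 1-chloro-2-methoxy-3-(3-methylbut-2-en-1-yl)-4-{[2-(trimethylsilyl)ethoxy]methoxy}benzene | COc1c(CC=C(C)C)c(OCOCC[Si](C)(C)C)ccc1Cl | intermediate
7 | 2-[2-methoxy-3-(3-methylbut-2-en-1-yl)-4-{[2-(trimethylsilyl)ethoxy]methoxy}phenyl]-4,4,5,5-tetramethyl-1,3,2-dioxaborolane | COc1c(CC=C(C)C)c(OCOCC[Si](C)(C)C)ccc1B1OC(C)(C)C(C)(C)O1 | intermediate
8 | 2-bromoprop-2-en-1-ol | C=C(Br)CO | starting material
9 | 2-[2-methoxy-3-(3-methylbut-2-en-1-yl)-4-{[2-(trimethylsilyl)ethoxy]methoxy}phenyl]prop-2-en-1-ol | COc1c(CC=C(C)C)c(OCOCC[Si](C)(C)C)ccc1C(=C)CO | intermediate
10 | {(2R)-2-[2-methoxy-3-(3-methylbut-2-en-1-yl)-4-{[2-(trimethylsilyl)ethoxy]methoxy}phenyl]oxiran-2-yl}methanol | OC[C@]1(c2ccc(OCOCC[Si](C)(C)C)c(CC=C(C)C)c2OC)CO1 | intermediate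
11 | (2S)-2-[2-methoxy-3-(3-methylbut-2-en-1-yl)-4-{[2-(trimethylsilyl)ethoxy]methoxy}phenyl]oxirane-2-carbaldehyde | O=C[C@]1(c2ccc(OCOCC[Si](C)(C)C)c(CC=C(C)C)c2OC)CO1 | intermediate
12 | 5-methoxyresorcinol (5-methoxybenzene-1,3-diol) | COc1cc(O)cc(O)c1 | starting material
13 | 1-methoxy-3,5-bis{[2-(trimethylsilyl)ethoxy]methoxy}benzene | COc1cc(OCOCC[Si](C)(C)C)cc(OCOCC[Si](C)(C)C)c1 | intermediate
14 | (4-methoxy-2,6-bis{[2-(trimethylsilyl)ethoxy]methoxy}phenyl)lithium (not isolated; drawn as monomer) | COc1cc(OCOCC[Si](C)(C)C)c([Li])c(OCOCC[Si](C)(C)C)c1 | intermediate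
15 | (4-methoxy-2,6-bis{[2-(trimethylsilyl)ethoxy]methoxy}phenyl){(2S)-2-[2-methoxy-3-(3-methylbut-2-en-1-yl)-4-{[2-(trimethylsilyl)ethoxy]methoxy}phenyl]oxiran-2-yl}methanol (both carbinol epimers) | COc1cc(OCOCC[Si](C)(C)C)c(c(OCOCC[Si](C)(C)C)c1)C(O)[C@]1(c2ccc(OCOCC[Si](C)(C)C)c(CC=C(C)C)c2OC)CO1 | intermediate
16 | (4-methoxy-2,6-bis{[2-(trimethylsilyl)ethoxy]methoxy}phenyl){(2S)-2-[2-methoxy-3-(3-methylbut-2-en-1-yl)-4-{[2-(trimethylsilyl)ethoxy]methoxy}phenyl]oxiran-2-yl}methanone | COc1cc(OCOCC[Si](C)(C)C)c(c(OCOCC[Si](C)(C)C)c1)C(=O)[C@]1(c2ccc(OCOCC[Si](C)(C)C)c(CC=C(C)C)c2OC)CO1 | intermediate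
17 | (2,6-dihydroxy-4-methoxyphenyl){(2S)-2-[2-methoxy-3-(3-methylbut-2-en-1-yl)-4-{[2-(trimethylsilyl)ethoxy]methoxy}phenyl]oxiran-2-yl}methanone, present as its tetrabutylammonium phenoxide (not isolated; drawn as the neutral diphenol) | COc1cc(O)c(c(O)c1)C(=O)[C@]1(c2ccc(OCOCC[Si](C)(C)C)c(CC=C(C)C)c2OC)CO1 | intermediate
18 | (3S)-3,5-dihydroxy-7-methoxy-3-[2-methoxy-3-(3-methylbut-2-en-1-yl)-4-{[2-(trimethylsilyl)ethoxy]methoxy}phenyl]-2,3-dihydro-4H-chromen-4-one (not isolated) | COc1cc(O)c2c(c1)OC[C@@](O)(c1ccc(OCOCC[Si](C)(C)C)c(CC=C(C)C)c1OC)C2=O | intermediate
19 | (3S)-3,5-dihydroxy-3-[4-hydroxy-2-methoxy-3-(3-methylbut-2-en-1-yl)phenyl]-7-methoxy-2,3-dihydro-4H-chromen-4-one | COc1cc(O)c2c(c1)OC[C@@](O)(c1ccc(O)c(CC=C(C)C)c1OC)C2=O | target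

## Step count and least certain steps

Total: 10 steps. Longest linear sequence: 9 steps (steps 1–6 and 8–10, from 1); the ring A branch (step 7) joins at step 8.

**Step 10 (key step).**
- What may go wrong: loss of the three acetals may be slower than base-induced decay of the epoxy ketone (attack of fluoride or phenoxide on the hindered carbonyl, acyloin-type shifts of the product alkoxide on heating). The electron-rich phenoxides may be hydroxymethylated by the formaldehyde released. Closure could also take the 5-exo course at C3.
- Fallback: ring A is unmasked by a method that needs neither fluoride nor heat. It sets out from 13 and returns at 17. The metalation of step 8 is quenched with 1,2-dibromotetrachloroethane to give 2-bromo-5-methoxy-1,3-bis(SEM-oxy)benzene F1. The acetals are removed (HCl, MeOH) to give 2-bromo-5-methoxybenzene-1,3-diol F2. Allyl bromide and K2CO3 in acetone give 2-bromo-5-methoxy-1,3-bis(allyloxy)benzene F3. Bromine–lithium exchange (n-BuLi, THF, −78 °C) gives [4-methoxy-2,6-bis(allyloxy)phenyl]lithium F4, which adds to 11 to give the bis(allyl) epoxy carbinol F5. Buffered Dess–Martin oxidation gives the bis(allyl) epoxy ketone F6. Pd(PPh3)4 with K2CO3 in MeOH at room temperature removes both allyl groups and gives phenoxide 17, which should close to 18 in the same carbonate medium. Isolated 18 then loses its one remaining, unactivated acetal under the fluoride conditions of step 10, at a stage where no oxirane is left.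

**Step 5.**
- What may go wrong: the tetravalent titanium alkoxide may open or rearrange the newly formed oxirane, whose benzylic carbon carries an ortho- and para-oxygenated arene (capture of isopropoxide or hydroperoxide at the benzylic carbon, or a Meinwald shift). Face selectivity may also fall below that of simple 2-alkyl allylic alcohols because of the ortho-substituted aryl group.
- Fallback: a nucleophilic, Lewis-acid-free epoxidation one oxidation level higher, setting out from 9 and returning at 11. MnO2 oxidises 9 to 2-[2-methoxy-3-prenyl-4-(SEM-oxy)phenyl]prop-2-enal F7. Iminium catalysis with a diarylprolinol silyl ether and aqueous H2O2 epoxidises the α-substituted acrolein directly to 11; the catalyst antipode is chosen to give the (2S) aldehyde. The prenyl alkene is inert to the nucleophilic oxidant, and the sequence needs no separate alcohol oxidation.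

**Step 8.**
- What may go wrong: metalation of 13 may occur partly at a carbon flanked by the methoxy group and one acetal, which would carry a regioisomeric ring A into the end game. Addition of the doubly ortho-substituted aryllithium to the α-quaternary aldehyde may be slow, and on warming the lithium alkoxide may undergo Payne-type oxirane migration.
- Fallback: the site of the carbanion is fixed before the valuable aldehyde is committed, setting out from 13 and returning at 14. The metalation product is brominated to 2-bromo-5-methoxy-1,3-bis(SEM-oxy)benzene F1 (as in the step 10 fallback) and purified at this simple stage. Bromine–lithium exchange with n-BuLi at −78 °C then gives 14 at the defined position and at a temperature where 11 can be added at once.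

**Step 3.**
- What may go wrong: oxidative addition into the electron-rich, ortho-substituted C–Cl bond may be slow. At the temperature then required, hydrodechlorination or migration of the prenyl double bond into conjugation may compete.
- Fallback: the bromo series, with an amide base in place of the alkyllithium and halogen–lithium exchange in place of palladium. It sets out from 3 and, in place of 1, from 4-bromo-3-methoxyphenol F8, and returns at 7. SEMCl and iPr2NEt give 1-bromo-2-methoxy-4-(SEM-oxy)benzene F9. Lithium 2,2,6,6-tetramethylpiperidide (THF, −78 °C), which deprotonates between the two oxygens without exchanging bromine, gives [3-bromo-2-methoxy-6-(SEM-oxy)phenyl]lithium F10. With catalytic CuBr·SMe2 and 3 this gives 1-bromo-2-methoxy-3-prenyl-4-(SEM-oxy)benzene F11. Bromine–lithium exchange (n-BuLi, −78 °C) gives [2-methoxy-3-prenyl-4-(SEM-oxy)phenyl]lithium F12, which is trapped with 2-isopropoxy-4,4,5,5-tetramethyl-1,3,2-dioxaborolane to give 7.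

## Further compounds

F1 | step 10 | 2-bromo-5-methoxy-1,3-bis{[2-(trimethylsilyl)ethoxy]methoxy}benzene | COc1cc(OCOCC[Si](C)(C)C)c(Br)c(OCOCC[Si](C)(C)C)c1
F2 | step 10 | 2-bromo-5-methoxybenzene-1,3-diol | COc1cc(O)c(Br)c(O)c1
F3 | step 10 | 2-bromo-5-methoxy-1,3-bis(prop-2-en-1-yloxy)benzene | COc1cc(OCC=C)c(Br)c(OCC=C)c1
F4 | step 10 | [4-methoxy-2,6-bis(prop-2-en-1-yloxy)phenyl]lithium | COc1cc(OCC=C)c([Li])c(OCC=C)c1
F5 | step 10 | [4-methoxy-2,6-bis(prop-2-en-1-yloxy)phenyl]{(2S)-2-[2-methoxy-3-(3-methylbut-2-en-1-yl)-4-{[2-(trimethylsilyl)ethoxy]methoxy}phenyl]oxiran-2-yl}methanol (both carbinol epimers) | COc1cc(OCC=C)c(c(OCC=C)c1)C(O)[C@]1(c2ccc(OCOCC[Si](C)(C)C)c(CC=C(C)C)c2OC)CO1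
F6 | step 10 | [4-methoxy-2,6-bis(prop-2-en-1-yloxy)phenyl]{(2S)-2-[2-methoxy-3-(3-methylbut-2-en-1-yl)-4-{[2-(trimethylsilyl)ethoxy]methoxy}phenyl]oxiran-2-yl}methanone | COc1cc(OCC=C)c(c(OCC=C)c1)C(=O)[C@]1(c2ccc(OCOCC[Si](C)(C)C)c(CC=C(C)C)c2OC)CO1
F7 | step 5 | 2-[2-methoxy-3-(3-methylbut-2-en-1-yl)-4-{[2-(trimethylsilyl)ethoxy]methoxy}phenyl]prop-2-enal | COc1c(CC=C(C)C)c(OCOCC[Si](C)(C)C)ccc1C(=C)C=O
F0 | step 8 | none | none
F8 | step 3 | 4-bromo-3-methoxyphenol | COc1cc(O)ccc1Br
F9 | step 3 | 1-bromo-2-methoxy-4-{[2-(trimethylsilyl)ethoxy]methoxy}benzene | COc1cc(OCOCC[Si](C)(C)C)ccc1Br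
F10 | step 3 | (3-bromo-2-methoxy-6-{[2-(trimethylsilyl)ethoxy]methoxy}phenyl)lithium | COc1c([Li])c(OCOCC[Si](C)(C)C)ccc1Br
F11 | step 3 | 1-bromo-2-methoxy-3-(3-methylbut-2-en-1-yl)-4-{[2-(trimethylsilyl)ethoxy]methoxy}benzene | COc1c(CC=C(C)C)c(OCOCC[Si](C)(C)C)ccc1Br
F12 | step 3 | [2-methoxy-3-(3-methylbut-2-en-1-yl)-4-{[2-(trimethylsilyl)ethoxy]methoxy}phenyl]lithium | COc1c(CC=C(C)C)c(OCOCC[Si](C)(C)C)ccc1[Li]
A1 | alternative 1 | 2-diazo-1-[4-methoxy-2,6-bis(methoxymethoxy)phenyl]-2-[2-methoxy-4-(methoxymethoxy)-3-(3-methylbut-2-en-1-yl)phenyl]ethan-1-one | COc1cc(OCOC)c(c(OCOC)c1)C(=O)C(=[N+]=[N-])c1ccc(OCOC)c(CC=C(C)C)c1OC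
A2 | alternative 1 | (2S)-2,3-dihydroxy-1-[4-methoxy-2,6-bis(methoxymethoxy)phenyl]-2-[2-methoxy-4-(methoxymethoxy)-3-(3-methylbut-2-en-1-yl)phenyl]propan-1-one | COc1cc(OCOC)c(c(OCOC)c1)C(=O)[C@@](O)(CO)c1ccc(OCOC)c(CC=C(C)C)c1OC
A3 | alternative 2 | methyl (2S)-3-hydroxy-2-(methoxymethoxy)-2-[2-methoxy-4-(methoxymethoxy)-3-(3-methylbut-2-en-1-yl)phenyl]propanoate | OC[C@@](OCOC)(c1ccc(OCOC)c(CC=C(C)C)c1OC)C(=O)OC
A4 | alternative 2 | 5-methoxy-3-(methoxymethoxy)-2-(trimethylsilyl)phenyl trifluoromethanesulfonate | COc1cc(OCOC)c([Si](C)(C)C)c(OS(=O)(=O)C(F)(F)F)c1
A5 | alternative 2 | (3S)-7-methoxy-3,5-bis(methoxymethoxy)-3-[2-methoxy-4-(methoxymethoxy)-3-(3-methylbut-2-en-1-yl)phenyl]-2,3-dihydro-4H-chromen-4-one | COc1cc(OCOC)c2c(c1)OC[C@@](OCOC)(c1ccc(OCOC)c(CC=C(C)C)c1OC)C2=O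
A6 | alternative 3 | 4-methoxy-2-(methoxymethoxy)-6-{2-[2-methoxy-4-(methoxymethoxy)-3-(3-methylbut-2-en-1-yl)phenyl]-2-oxoethoxy}benzaldehyde | COc1cc(OCOC)c(C=O)c(c1)OCC(=O)c1ccc(OCOC)c(CC=C(C)C)c1OC
A7 | alternative 3 | (3S)-3-hydroxy-7-methoxy-5-(methoxymethoxy)-3-[2-methoxy-4-(methoxymethoxy)-3-(3-methylbut-2-en-1-yl)phenyl]-2,3-dihydro-4H-chromen-4-one | COc1cc(OCOC)c2c(c1)OC[C@@](O)(c1ccc(OCOC)c(CC=C(C)C)c1OC)C2=O
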